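## Retrosynthetic overview

1. The strategy rests on ring B carrying the C7 isopropenyl group next to, and trans to, the C8 oxygen (the homoallylic alcohol unit C12=C11–C7–C8–O). C7–C8 is therefore cut as a Lewis-acid carbonyl-ene bond between a C8 aldehyde on the C10 arm and the prenyl group on C5; this closes ring B last.
2. In the chair that leads to the target the C9 oxygen is axial on ring B and lies over C2 of ring A. O9 and the C2 carbonyl are therefore joined as one internal methyl ketal (6-oxabicyclo[3.2.1]octane), which protects C2, masks O9 and fixes that chair. The esters follow ring closure: C8 acetate, ketal hydrolysis, C9 tiglate.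
3. The C9–C8 arm comes from a Mukaiyama–Michael addition to a 4,4,5-trisubstituted cyclohexenone (sets C10), followed by oxidation to the α-keto ester and Felkin–Anh reduction (sets C9).
4. C4 and C5 of ring A come from copper-catalysed asymmetric methyl addition to 2-methylcyclohexenone with prenyl bromide trapping; a Wharton transposition then moves the carbonyl from C10 to C2.
5. Ring order: ring A (present from the start), the temporary oxygen bridge, then ring B.

Key step: step 13

Remark: eremophilane numbering is used throughout (ring A = C1–C5, C10; ring B = C5–C10; C14 = methyl on C5; C15 = methyl on C4; C11–C13 = isopropenyl on C7).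

Remark: a spiro-dioxolane at C2 with a separate ether at C9 would place a ketal oxygen syn-axial to O9 in the only chair that gives the target, and the chair with all ring-B substituents equatorial would instead give the C7,C8-bis-epimer. The internal ketal removes both problems.

Assumption: the phosphoramidite enantiomer that gives the 3S adduct in step 1 is fixed by a test run on 1.

## Route

Step 1
Reactants: 1 2-methylcyclohex-2-en-1-one; 2 prenyl bromide
Product: 5 (2R,3S)-2,3-dimethyl-2-(3-methylbut-2-en-1-yl)cyclohexan-1-one, via dimethylaluminium enolate 3 (not isolated), via lithium aluminate enolate 4 (not isolated)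
Conditions: Me3Al, Cu(O2CC4H3S) (copper thiophene-2-carboxylate, cat.), BINOL bis(1-phenylethyl)amine phosphoramidite (cat.), Et2O, −30 °C; then MeLi, THF, −30 °C; then 2, HMPA, −30 °C → rt
Reagents that add atoms: trimethylaluminium, C[Al](C)C
Why: Copper-catalysed asymmetric conjugate addition sets C4 under ligand control; the aluminium enolate, activated as its ate complex, should be alkylated at C5 anti to the neighbouring C4 methyl (conjugate addition–enolate alkylation), giving cis methyls and a trans prenyl group.

Step 2
Reactants: 5 (2R,3S)-2,3-dimethyl-2-(3-methylbut-2-en-1-yl)cyclohexan-1-one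
Product: 7 (5S,6R)-5,6-dimethyl-6-(3-methylbut-2-en-1-yl)cyclohex-2-en-1-one, via lithium enolate 6 (not isolated)
Conditions: LiN(i-Pr)2, THF, −78 °C; then PhS(Cl)=N-t-Bu, −78 °C
Reagents that add atoms: none
Why: Mukaiyama dehydrogenation: the only possible enolate (towards C1, since C5 is quaternary) is sulfenylated and the adduct eliminates at low temperature; the prenyl alkene and both stereocentres are untouched.

Step 3
Reactants: 7 (5S,6R)-5,6-dimethyl-6-(3-methylbut-2-en-1-yl)cyclohex-2-en-1-one
Product: 8 2,3-epoxy ketone with the oxirane cis to the prenyl group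
Conditions: 30% H2O2, NaOH (cat.), MeOH, 0 °C
Reagents that add atoms: hydrogen peroxide, OO
Why: Weitz–Scheffer nucleophilic epoxidation attacks only the electron-poor enone double bond; hydroperoxide should add at C2 trans to the C4 methyl, but the epoxide configuration is erased in step 5, so both epimers can be carried.

Step 4
Reactants: 8 2,3-epoxy ketone
Product: 10 (1S,4R,5S)-4,5-dimethyl-4-(3-methylbut-2-en-1-yl)cyclohex-2-en-1-ol, via epoxy hydrazone 9 (not isolated)
Conditions: N2H4·H2O, AcOH (cat.), MeOH, 0 °C → rt
Reagents that add atoms: none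
Why: Wharton transposition: the epoxy hydrazone fragments with loss of dinitrogen, placing the alkene at C1=C10 and leaving the oxygen on C2.

Step 5
Reactants: 10 (1S,4R,5S)-4,5-dimethyl-4-(3-methylbut-2-en-1-yl)cyclohex-2-en-1-ol
Product: 11 (4R,5S)-4,5-dimethyl-4-(3-methylbut-2-en-1-yl)cyclohex-2-en-1-one
Conditions: Dess–Martin periodinane, CH2Cl2, 0 °C → rt
Reagents that add atoms: none
Why: Dess–Martin oxidation of the allylic alcohol gives the transposed enone with C10 as an unsubstituted β-carbon; the prenyl group is inert.

Step 6
Reactants: 11 (4R,5S)-4,5-dimethyl-4-(3-methylbut-2-en-1-yl)cyclohex-2-en-1-one; 12 1-(tert-butyldimethylsilyloxy)-1-methoxyethene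
Product: 14 methyl 2-[2,3-dimethyl-2-(3-methylbut-2-en-1-yl)-5-oxocyclohexyl]acetate (ester arm on C10 cis to prenyl), via silyl enol ether 13 (not isolated)
Conditions: 12, t-BuMe2SiOTf (cat.), CH2Cl2, −78 °C; then 1 M HCl, THF, 0 °C
Reagents that add atoms: none
Why: Mukaiyama–Michael addition: the silyl-activated enone should be attacked axially at C10 on the half-chair with the C4 methyl equatorial, anti to the axial C5 methyl and trans to the C4 methyl, which puts the new arm cis to the prenyl group.

Step 7
Reactants: 14 keto ester
Product: 15 C2 dimethyl ketal of 14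
Conditions: HC(OMe)3, MeOH, PPTS (cat.), rt
Reagents that add atoms: trimethyl orthoformate, COC(OC)OC
Why: Acid-catalysed ketalisation with orthoformate as water scavenger masks the C2 ketone for the enolate and hydride steps and provides the leaving group for the later internal ketal.

Step 8
Reactants: 15 dimethyl ketal ester
Product: 17 α-hydroxy ester (9R expected as major epimer), via potassium enolate 16 (not isolated)
Conditions: KN(SiMe3)2, THF, −78 °C; then 2-(phenylsulfonyl)-3-phenyloxaziridine; then AcOH
Reagents that add atoms: 2-(phenylsulfonyl)-3-phenyloxaziridine, O=S(=O)(N1OC1c1ccccc1)c1ccccc1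
Why: Davis oxidation of the ester enolate places oxygen on C9; the configuration formed here does not matter because it is erased in step 9.

Step 9
Reactants: 17 α-hydroxy ester
Product: 18 α-keto ester (C9 ketone)
Conditions: Dess–Martin periodinane, pyridine, CH2Cl2, 0 °C → rt
Reagents that add atoms: none
Why: Dess–Martin oxidation under buffered, base-free conditions should keep the dimethyl ketal and avoid enolisation towards C10.

Step 10
Reactants: 18 α-keto ester
Product: 19 (9S)-α-hydroxy ester
Conditions: LiBH(s-Bu)3, THF, −78 °C; then AcOH
Reagents that add atoms: none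
Why: Felkin–Anh reduction: the bulky hydride should attack the C9 ketone anti to the quaternary C5 with H10 on the ester side, giving the 9S alcohol; the ester is not reduced at −78 °C.

Step 11
Reactants: 19 (9S)-α-hydroxy ester
Product: 20 internal methyl ketal (C2–O–C9 bridge, ester arm on the C5 side)
Conditions: PPTS (cat.), toluene, 5 Å molecular sieves, 60 °C
Reagents that add atoms: none
Why: Intramolecular transketalisation: the oxocarbenium ion at C2 is captured by the C9 hydroxyl once the arm is axial; removal of methanol drives closure, and the bridge fixes the C2 configuration.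

Step 12
Reactants: 20 internal methyl ketal ester
Product: 22 aldehyde (key-step precursor), via aluminium hemiacetal 21 (not isolated)
Conditions: i-Bu2AlH, CH2Cl2, −78 °C; then MeOH, aq. KNaC4H4O6
Reagents that add atoms: none
Why: Partial reduction with i-Bu2AlH: the α-alkoxy ester gives a chelated aluminium hemiacetal that is stable at −78 °C and releases the aldehyde on work-up without epimerising C9.

Step 13
Reactants: 22 aldehyde
Product: 24 tricyclic ene product (C8 hydroxyl cis to O9, trans to isopropenyl), via chloro(methyl)aluminium alkoxide 23 (not isolated)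
Conditions: Me2AlCl (2.5 equiv), CH2Cl2, −78 °C; then aq. NaHCO3
Reagents that add atoms: none
Why: Me2AlCl binds the aldehyde oxygen and the neighbouring ketal oxygen O9; C7 of the prenyl alkene adds to C8 while a methyl hydrogen passes to oxygen through a six-membered array, and the alcohol complex loses methane to alkoxide 23, which makes the closure irreversible; this is the Lewis-acid carbonyl-ene cyclisation known from citronellal to isopulegol. Ring B closes in the 6-exo mode at the carbonyl carbon through a chair, with both the C8=O and C7=C11 bonds outside the new ring. C7 is set by the bridge: it holds the C9 arm axial on ring A with the aldehyde on the prenyl side, so only the chair with C5–C4 axial and the C5 methyl equatorial on the new ring is open, and in it the isopropylidene unit must be equatorial (an axial one would meet C4 and O9), which places the isopropenyl group cis to the C5 methyl. C8 is set by the complexed oxygen taking the equatorial position, trans to the C7 substituent as in isopulegol; this is also the position gauche to O9 required by a five-membered aluminium chelate, so the hydroxyl ends cis to O9. The step needs aldehyde-selective activation with the ketal left closed; low temperature, the poor ionisation of a bridgehead ketal and the pre-folded, strained aldehyde should secure this, and Me2AlCl scavenges protons so the new isopropenyl group does not react further.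

Step 14
Reactants: 24 tricyclic ene product
Product: 25 C8 acetate of 24
Conditions: Ac2O, pyridine, DMAP (cat.), CH2Cl2, rt
Reagents that add atoms: acetic anhydride, CC(=O)OC(C)=O
Why: DMAP-catalysed acetylation of the only free hydroxyl, which is equatorial and unhindered.

Step 15
Reactants: 25 acetate
Product: 26 8-acetoxy-9-hydroxy-cis-eremophil-11-en-2-one
Conditions: AcOH/H2O/THF, 40 °C
Reagents that add atoms: water, O
Why: Mild acid hydrolysis of the mixed ketal frees the C2 ketone and the axial C9 hydroxyl in one operation without breaking the C9–O bond; the acetate and isopropenyl group should survive, and 26 may sit in equilibrium with its C2/O9 hemiketal.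

Step 16
Reactants: 26 8-acetoxy-9-hydroxy-cis-eremophil-11-en-2-one; 27 tigloyl chloride
Product: 28 CNP0204573.1 (8-acetoxy-9-tigloyloxy-cis-eremophil-11-en-2-one)
Conditions: 27, Et3N, DMAP, CH2Cl2, 0 °C → rt
Reagents that add atoms: none
Why: DMAP-catalysed acylation (acyl-pyridinium transfer) of the C9 hydroxyl keeps the E geometry of the acid chloride; the acetate already sits on the more stable equatorial oxygen, so migration is not favoured.

## Compound list

1 | 2-methylcyclohex-2-en-1-one | CC1=CCCCC1=O | starting material
2 | prenyl bromide (1-bromo-3-methylbut-2-ene) | CC(C)=CCBr | starting material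
3 | dimethylaluminium (3S)-2,3-dimethylcyclohex-1-en-1-olate | CC1=C(O[Al](C)C)CCC[C@@H]1C | intermediate
4 | lithium trimethylaluminate of the same enolate | [Li+].CC1=C(O[Al-](C)(C)C)CCC[C@@H]1C | intermediate
5 | (2R,3S)-2,3-dimethyl-2-(3-methylbut-2-en-1-yl)cyclohexan-1-one (methyls cis) | CC(C)=CC[C@@]1(C)C(=O)CCC[C@@H]1C | intermediate
6 | lithium enolate of 5 (C1=C10) | CC(C)=CC[C@@]1(C)C([O-])=CCC[C@@H]1C.[Li+] | intermediate
7 | (5S,6R)-5,6-dimethyl-6-(3-methylbut-2-en-1-yl)cyclohex-2-en-1-one | CC(C)=CC[C@@]1(C)C(=O)C=CC[C@@H]1C | intermediate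
8 | 2,3-epoxide of 7, oxirane cis to prenyl (expected major epimer) | CC(C)=CC[C@@]1(C)C(=O)[C@H]2O[C@H]2C[C@@H]1C | intermediate
9 | hydrazone of 8 | CC(C)=CC[C@@]1(C)C(=NN)[C@H]2O[C@H]2C[C@@H]1C | intermediate
10 | (1S,4R,5S)-4,5-dimethyl-4-(3-methylbut-2-en-1-yl)cyclohex-2-en-1-ol (expected major epimer) | CC(C)=CC[C@@]1(C)C=C[C@@H](O)C[C@@H]1C | intermediate
11 | (4R,5S)-4,5-dimethyl-4-(3-methylbut-2-en-1-yl)cyclohex-2-en-1-one | CC(C)=CC[C@@]1(C)C=CC(=O)C[C@@H]1C | intermediate
12 | 1-(tert-butyldimethylsilyloxy)-1-methoxyethene | COC(=C)O[Si](C)(C)C(C)(C)C | starting material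
13 | tert-butyldimethylsilyl enol ether (C1=C2) of 14 | CC(C)=CC[C@@]1(C)[C@H](C=C(O[Si](C)(C)C(C)(C)C)C[C@@H]1C)CC(=O)OC | intermediate
14 | methyl 2-[2,3-dimethyl-2-(3-methylbut-2-en-1-yl)-5-oxocyclohexyl]acetate; ester arm (C10) cis to prenyl, C4/C5 methyls cis | CC(C)=CC[C@@]1(C)[C@H](CC(=O)C[C@@H]1C)CC(=O)OC | intermediate
15 | C2 dimethyl ketal of 14 | CC(C)=CC[C@@]1(C)[C@H](CC(OC)(OC)C[C@@H]1C)CC(=O)OC | intermediate
16 | potassium enolate of 15 | CC(C)=CC[C@@]1(C)[C@H](CC(OC)(OC)C[C@@H]1C)C=C([O-])OC.[K+] | intermediate
17 | (9R)-α-hydroxy ester of 15 (expected major; both C9 epimers carried) | CC(C)=CC[C@@]1(C)[C@H](CC(OC)(OC)C[C@@H]1C)[C@@H](O)C(=O)OC | intermediate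
18 | α-keto ester (C9 ketone) | CC(C)=CC[C@@]1(C)[C@H](CC(OC)(OC)C[C@@H]1C)C(=O)C(=O)OC | intermediate
19 | (9S)-α-hydroxy ester | CC(C)=CC[C@@]1(C)[C@H](CC(OC)(OC)C[C@@H]1C)[C@H](O)C(=O)OC | intermediate
20 | internal methyl ketal ester: 6-oxabicyclo[3.2.1]octane with C2(OMe)–O–C9 bridge, ester arm towards C5 | CC(C)=CC[C@@]1(C)[C@@H]2C[C@@](OC)(O[C@@H]2C(=O)OC)C[C@@H]1C | intermediate
21 | diisobutylaluminium hemiacetal of 20 | CC(C)=CC[C@@]1(C)[C@@H]2C[C@@](OC)(O[C@@H]2C(OC)O[Al](CC(C)C)CC(C)C)C[C@@H]1C | intermediate
22 | internal-ketal aldehyde (key-step precursor): C5 prenyl, C8 aldehyde on C9, C2–O–C9 bridge | CC(C)=CC[C@@]1(C)[C@@H]2C[C@@](OC)(O[C@@H]2C=O)C[C@@H]1C | intermediate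
23 | chloro(methyl)aluminium alkoxide of 24 | C=C(C)[C@H]1C[C@@]2(C)[C@@H]3C[C@@](OC)(O[C@@H]3[C@@H]1O[Al](C)Cl)C[C@@H]2C | intermediate
24 | ene product: cis-eremophil-11-ene with C8 hydroxyl (cis to O9, trans to isopropenyl), C2 methoxy and C2–O–C9 bridge; isopropenyl cis to the C5 methyl | C=C(C)[C@H]1C[C@@]2(C)[C@@H]3C[C@@](OC)(O[C@@H]3[C@@H]1O)C[C@@H]2C | intermediate
25 | C8 acetate of 24 | C=C(C)[C@H]1C[C@@]2(C)[C@@H]3C[C@@](OC)(O[C@@H]3[C@@H]1OC(C)=O)C[C@@H]2C | intermediate
26 | 8-acetoxy-9-hydroxy-cis-eremophil-11-en-2-one (9S, hydroxyl cis to the acetate) | C=C(C)[C@H]1C[C@@]2(C)[C@H](CC(=O)C[C@@H]2C)[C@H](O)[C@@H]1OC(C)=O | intermediate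
27 | tigloyl chloride ((E)-2-methylbut-2-enoyl chloride) | C/C=C(\C)C(=O)Cl | starting material
28 | CNP0204573.1: 8-acetoxy-9-[(E)-2-methylbut-2-enoyloxy]-cis-eremophil-11-en-2-one | C=C(C)[C@H]1C[C@@]2(C)[C@H](CC(=O)C[C@@H]2C)[C@H](OC(=O)/C(C)=C/C)[C@@H]1OC(C)=O | target

## Step count and risks

Total step count: 16. Longest linear sequence: 16 steps (1 → 28).

Steps most likely to fail:

1. Step 13 (key step). Facial control at C8 may be lost if the aldehyde reacts through the non-chelated rotamer with its oxygen axial and anti to O9, or if the Lewis acid partly opens the ketal before cyclisation. Fallback: starting from 22, the cyclisation is run as before and the mixture of 24 and its C8 epimer, the axial alcohol F1, is not separated. It is oxidised with Dess–Martin periodinane to the C8 ketone F2, and this is reduced with NaBH4 and CeCl3·7H2O in MeOH at −78 °C. Axial hydride delivery anti to the axial C9–O bond should give the equatorial alcohol, so the sequence rejoins the route at 24 with C8 set by ketone reduction instead of by the ene transition state.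

2. Step 11. Ring closure may stall because the ester arm of the 9S alcohol is pressed against the prenyl CH2 in the bridged ketal, so that loss of methanol gives enol ether instead of the bridge. Fallback: starting from 17, whose 9R hydroxyl closes the bridge with the ester arm pointing away from C5, the same PPTS/toluene conditions should give the unstrained exo ketal ester F3. Deprotonation with LiN(i-Pr)2 at −78 °C gives the lithium enolate F4, and kinetic protonation with a hindered phenol from the open exo face turns the ester arm to the C5 side, arriving at 20. This route sets C9 by enolate protonation and omits steps 9 and 10.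

3. Step 16. Acylation of the axial, concave C9 hydroxyl (partly held as the hemiketal with C2) may be slow enough for base-mediated acetyl migration from O8 to O9, followed by tigloylation at O8. Fallback: starting from 26, the hydroxyl is acylated under neutral conditions with 2-(diethoxyphosphoryl)propanoic acid and dicyclohexylcarbodiimide, which react through a phosphonoketene that acylates hindered alcohols, to give the phosphonate ester F5. Horner–Wadsworth–Emmons olefination with acetaldehyde (LiCl, DBU, MeCN) then builds the (E)-2-methylbut-2-enoate in place and rejoins the route at 28.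

Further compounds
F1 | step 13 | C8 epimer of 24 (axial C8 hydroxyl) | C=C(C)[C@H]1C[C@@]2(C)[C@@H]3C[C@@](OC)(O[C@@H]3[C@H]1O)C[C@@H]2C
F2 | step 13 | C8 ketone derived from 24 and F1 | C=C(C)[C@H]1C[C@@]2(C)[C@@H]3C[C@@](OC)(O[C@@H]3C1=O)C[C@@H]2C
F3 | step 11 | internal methyl ketal ester with exo ester arm (9R) | CC(C)=CC[C@@]1(C)[C@@H]2C[C@@](OC)(O[C@H]2C(=O)OC)C[C@@H]1C
F4 | step 11 | lithium enolate of F3 | CC(C)=CC[C@@]1(C)[C@@H]2C[C@@](OC)(OC2=C([O-])OC)C[C@@H]1C.[Li+]
F5 | step 16 | 2-(diethoxyphosphoryl)propanoate of 26 at O9 | C=C(C)[C@H]1C[C@@]2(C)[C@H](CC(=O)C[C@@H]2C)[C@H](OC(=O)C(C)P(=O)(OCC)OCC)[C@@H]1OC(C)=O
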